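The choice between faster dissolution and higher solubility for the flask is made on the fraction of starting material left, not on the fraction made.

| flask | starting material | solid reagent | remark | time |
|---|---|---|---|---|
| maple | 0.40 M | 2 M | run made earlier |  |
| ash | 0.60 M | 2 M | run made earlier |  |
| flask | 0.80 M | 2.00 M |  | 5.0 h |

| run | time / h | mono adduct / % | starting material / % |
|---|---|---|---|
| maple | 0.833 | 2.2 | 97.5 |
| maple | 1.50 | 6.6 | 94.3 |
| maple | 2.50 | 11.4 | 87.9 |
| maple | 3.00 | 14.4 | 82.6 |
| maple | 4.00 | 21.1 | 77.1 |
| maple | 5.00 | 26.6 | 70.5 |
| maple | 6.00 | 29.5 | 62.9 |
| ash | 0.333 | 0 | 99.1 |
| ash | 1.00 | 1.6 | 97.6 |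
| ash | 1.50 | 6.7 | 93.1 |
| ash | 2.50 | 10.5 | 86.4 |
| ash | 4.00 | 19.4 | 74.8 |
| ash | 5.00 | 25.5 | 70.8 |
| ash | 6.00 | 30.3 | 66.1 |

(standard deviation of a reading: 1 percentage point)

- solid reagent is a solid; its amount is given per volume of the solution
- at the start none of the solid reagent is in solution

- north-west: doubling the dissolution coefficient of the solid reagent, all else as stated
- north: doubling the solubility of the solid reagent, all else as stated

- the mono adduct standing at 5.0 h, as a percentage of the starting material charged
- the change that raises the amount of mono adduct at 5.0 h, in percent of the starting material charged most ("none" if none brings more than 2 percentage points) (north-west / north / none)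
- amount of mono adduct at 5.0 h, in percent of the starting material charged, after north-west

Pooling maple and ash between 2.50 h and 6.00 h gives the reading 0.0860 /h for κ, the fall of ln(fraction left) per hour, a pseudo-first-order constant.

Two extreme versions of the runs bracket the readings. With the reagent dissolved from the first moment, the reckoning leaves 80.7 % of the starting material at 2.50 h; with no reaction before then, it leaves the whole charge. The pooled runs hold 87.2 %, between the two. Running the late line back to a full charge gives a dead time θ of 0.901 h.

My reckoning carries κ and θ unchanged to 0.80 M, so it puts the starting material left in the flask at exp(−κ(t − θ)), or 70.3 %, at 5.0 h. In the runs, mono adduct was 88.8 % of what had gone by 5.00 h, which gives 26.4 % mono adduct for the flask. I take north-west as cutting θ to 0.451 h, which gives 28.7 %. I take north as setting κ to 0.172 /h with θ held, which gives 44.9 %, more than north-west.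

The forecast gave 25.5 % of mono adduct (22.5 % to 27.5 %), lower than my 26.4 %; it chose north and gave 28 % (25 % to 31 %) after north-west, on the ground that “Doubling the solubility doubles the dissolved reagent”.

The flask gives 23.8 % of mono adduct. North adds 14 percentage points, more than the 4.1 points of north-west, which reaches 27.9 %. The equations follow, with the dissolved reagent as coupling partner:

    starting material + coupling partner → mono adduct (k = 0.00485 /M/min)
    starting material + coupling partner → other mono adduct (k = 4.57 × 10⁻⁴ /M/min)
    solid reagent ⇌ coupling partner, rate k3*(cs3 - [coupling partner]) while solid is left; crystals form when [coupling partner] > cs3 (solubility = 0.330 M, k = 0.0138 /min)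
    coupling partner + other mono adduct → double product (k = 0.00444 /M/min)
    coupling partner + mono adduct → double product (k = 0.00247 /M/min)

The flask has 72 % of its starting material left at 5.00 h, against the 70.3 % reckoned with κ and θ. For a neighbouring flask with the same charges, read at 20 h, the same line gives 19.3 % of the starting material left, and that neighbour holds 19.3 %. That neighbour has lost 80.7 % of the charge, and in percent of the same charge it holds 3.14 % other mono adduct, 31.1 % double product and 46.5 % mono adduct.

The data are simulated with constants of no real substance, and the scatter is random.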